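## Retrosynthetic overview

1. Target ⇐ hydrogenolysis of five benzyl ethers; pyranone ring C is made last, by acylating the polyanion of an A-ring α-methoxy ketone with a dihydrobenzofuran-5-carbonyl chloride and closing with acid.
2. That acid ⇐ the aryl bromide (Br–Li exchange, CO2).
3. Dihydrofuran ring (made first) ⇐ C2–C3 bond between an o-quinone methide carbon and a benzylic carbon whose polarity is reversed as a chiral sulfonium ylide (an α-oxybenzyl anion equivalent), then C2–O closure; this one [4+1] step sets both stereocentres.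
4. o-Quinone methide precursor ⇐ 2,5-bis(benzyloxy)benzaldehyde (Dakin oxidation, bromination), 4-(benzyloxy)benzaldehyde and a sulfinate.
5. A-ring ketone ⇐ 2-methylresorcinol (MOM ethers, C–H borylation/oxidation para to the methyl, ortho-acylation), which fixes the 6-methyl regiochemistry.

Assumption: sulfide 15 with the (1R,4R,5R) configuration is taken to deliver the 2S centre (the facial sense it shows in trans-epoxide formation); if a pilot run shows the opposite sense, its enantiomer from (S)-limonene is used with nothing else changed.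
Assumption: 5, 8, 12, 14 and 15 are bought as catalog compounds.

## Route

Step 1
Reactants: 1 2-methylresorcinol
Product: 2 bis-MOM ether 1,3-bis(methoxymethoxy)-2-methylbenzene
Conditions: NaH (2.4 equiv), MOMCl (2.4 equiv), DMF, 0 °C to rt
Reagents that add atoms: chloromethyl methyl ether, COCCl
Why: Williamson-type O-alkylation of both phenoxides (MOM protection); no stereocentre is involved.

Step 2
Reactants: 2 1,3-bis(methoxymethoxy)-2-methylbenzene
Product: 4 phenol 3,5-bis(methoxymethoxy)-4-methylphenol, via aryl boronate 3 (not isolated)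
Conditions: [Ir(OMe)(cod)]2 (1.5 mol %), 4,4'-di-tert-butyl-2,2'-bipyridine (3 mol %), B2pin2 (0.6 equiv), THF, 80 °C; then KHSO5 (as the triple salt 2KHSO5·KHSO4·K2SO4), acetone–H2O, 0 °C to rt
Reagents that add atoms: potassium peroxymonosulfate, [K+].[O-]S(=O)(=O)OO
Why: Sterically controlled iridium-catalysed C–H borylation touches only C5 (the one C–H not ortho to a substituent; MOM ethers carry no competing aryl C–H), and oxidation of the C–B bond leaves the only free OH para to the methyl group, the oxygen that must become O1 of the 6-methylchromone.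

Step 3
Reactants: 4 3,5-bis(methoxymethoxy)-4-methylphenol; 5 N,2-dimethoxy-N-methylacetamide
Product: 7 ketone 1-[6-hydroxy-2,4-bis(methoxymethoxy)-3-methylphenyl]-2-methoxyethan-1-one, via dilithio phenoxide 6 (not isolated)
Conditions: n-BuLi (2.2 equiv), TMEDA, THF, 0 °C; then 5, −78 °C to rt; AcOH quench
Reagents that add atoms: none
Why: Directed ortho-metalation: after O-lithiation the second n-BuLi removes a ring proton flanked by OLi and OMOM (the two such sites are equivalent), and the aryllithium is acylated once by the Weinreb amide through its stable chelated adduct.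

Step 4
Reactants: 8 2,5-bis(benzyloxy)benzaldehyde
Product: 10 phenol 2,5-bis(benzyloxy)phenol, via aryl formate 9 (not isolated)
Conditions: mCPBA, CH2Cl2, rt; then MeOH, Et3N (cat.), rt
Reagents that add atoms: 3-chloroperoxybenzoic acid, OOC(=O)c1cccc(Cl)c1
Why: Dakin-type Baeyer–Villiger oxidation in which the electron-rich ortho-alkoxy aryl group migrates, followed by methanolysis of the labile aryl formate.

Step 5
Reactants: 10 2,5-bis(benzyloxy)phenol
Product: 11 bromophenol 2,5-bis(benzyloxy)-4-bromophenol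
Conditions: NBS (1.0 equiv), MeCN, −20 to 0 °C
Reagents that add atoms: N-bromosuccinimide, O=C1CCC(=O)N1Br
Why: Electrophilic aromatic bromination goes para to the free OH (also ortho to an OBn and the less hindered of the two activated sites), which blocks that position and installs the later carboxyl handle.

Step 6
Reactants: 11 2,5-bis(benzyloxy)-4-bromophenol; 12 4-(benzyloxy)benzaldehyde
Product: 13 sulfone 3,6-bis(benzyloxy)-4-bromo-2-{[4-(benzyloxy)phenyl](4-methylbenzenesulfonyl)methyl}phenol (racemic)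
Conditions: p-TolSO2Na (1.5 equiv), HCO2H–H2O–THF, rt
Reagents that add atoms: sodium 4-methylbenzenesulfinate, Cc1ccc(cc1)S(=O)[O-].[Na+]
Why: Three-component Friedel–Crafts-type (Mannich-like) α-sulfonylalkylation at the only remaining position ortho to OH, the sulfinate trapping the transient o-quinone methide; the racemic centre is erased in step 8.

Step 7
Reactants: 14 3,5-bis(benzyloxy)benzyl bromide; 15 (1R,4R,5R)-isothiocineole
Product: 16 sulfonium triflate (1R,4R,5R)-6-[3,5-bis(benzyloxy)benzyl]-4,7,7-trimethyl-6-thiabicyclo[3.2.1]octan-6-ium trifluoromethanesulfonate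
Conditions: LiOSO2CF3 (5 equiv), CH2Cl2–H2O, rt
Reagents that add atoms: lithium trifluoromethanesulfonate, [Li+].[O-]S(=O)(=O)C(F)(F)F
Why: SN2 S-benzylation of the bicyclic sulfide on its exposed lone pair with anion metathesis, giving a single epimer at sulfur.

Step 8
Reactants: 13 sulfone; 16 sulfonium triflate
Product: 20 bromide (2S,3S)-4,7-bis(benzyloxy)-2-[3,5-bis(benzyloxy)phenyl]-3-[4-(benzyloxy)phenyl]-5-bromo-2,3-dihydro-1-benzofuran, via o-quinone methide 17 (not isolated), via sulfonium ylide 18 (not isolated), via betaine 19 (not isolated)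
Conditions: Cs2CO3 (3 equiv), 16 (1.2 equiv), MeCN–CH2Cl2, −20 °C to rt
Reagents that add atoms: none
Why: Proposed new method: a polarity-reversed [4+1] annulation in which both C2 and C3 are natively electrophilic (C3 as the methide carbon of 17 formed by E1cB loss of sulfinate, C2 as a benzylic carbon at the benzyl halide/aldehyde level) and C2 is made nucleophilic as ylide 18, which adds 1,4 to 17 through the aryl/aryl-transoid transition state to give betaine 19, whose phenoxide then displaces the sulfide by 5-exo SN2 with inversion to give the trans ring; the rigid bicyclic sulfide fixes the ylide conformation and shields one face so that C2 is set as S and C3 follows as S from the trans preference; the closest known reactions are the racemic sulfonium ylide/o-quinone methide [4+1] annulation of 2-(tosylalkyl)phenols under carbonate base and the highly enantioselective trans-epoxidation and aziridination by this class of benzylic ylide.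

Step 9
Reactants: 20 bromide
Product: 22 acid (2S,3S)-4,7-bis(benzyloxy)-2-[3,5-bis(benzyloxy)phenyl]-3-[4-(benzyloxy)phenyl]-2,3-dihydro-1-benzofuran-5-carboxylic acid, via aryllithium 21 (not isolated)
Conditions: n-BuLi (1.1 equiv), THF, −78 °C; CO2; aq. HCl work-up
Reagents that add atoms: carbon dioxide, O=C=O
Why: Bromine–lithium exchange (much faster at −78 °C than any benzylic deprotonation) and carboxylation of the aryllithium; the stereocentres are not touched.

Step 10
Reactants: 22 acid; 7 ketone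
Product: 26 flavone 2-[(2S,3S)-4,7-bis(benzyloxy)-2-[3,5-bis(benzyloxy)phenyl]-3-[4-(benzyloxy)phenyl]-2,3-dihydro-1-benzofuran-5-yl]-5,7-dihydroxy-3-methoxy-6-methyl-4H-chromen-4-one, via acid chloride 23 (not isolated), via diketone 24 (not isolated), via bis-MOM flavone 25 (not isolated)
Conditions: (COCl)2, DMF (cat.), CH2Cl2, 0 °C to rt, evaporate; add to 7 + LiN(SiMe3)2 (3.5 equiv), THF, −78 °C to rt; then conc. HCl, MeOH, 50 °C
Reagents that add atoms: none
Why: Baker–Venkataraman-type diketone synthesis by C-acylation of the lithium polyanion of 7 (any O-acyl product rearranges to the same diketone under the excess base), then acid cyclodehydration through the only free OH (para to methyl, hence the 6-methyl isomer) and cleavage of the two MOM acetals, with benzyl ethers, 3-OMe and the trans-dihydrofuran inert to methanolic HCl.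

Step 11
Reactants: 26 flavone
Product: 27 target 2-[(2S,3S)-2-(3,5-dihydroxyphenyl)-4,7-dihydroxy-3-(4-hydroxyphenyl)-2,3-dihydro-1-benzofuran-5-yl]-5,7-dihydroxy-3-methoxy-6-methyl-4H-chromen-4-one
Conditions: H2 (1 atm), 10% Pd/C, degassed THF–MeOH, rt; work-up under argon
Reagents that add atoms: none
Why: Catalytic hydrogenolysis removes the five primary benzyl ethers while the flavone C2=C3/C4=O and the hindered cyclic benzylic C2–O bond survive, as in deprotections of benzylated flavonols and flavans; the stereocentres are untouched and the hydroquinone product is kept from air.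

## Compound list

1 | 2-methylresorcinol (2-methylbenzene-1,3-diol) | Cc1c(O)cccc1O | starting material
2 | 1,3-bis(methoxymethoxy)-2-methylbenzene | COCOc1cccc(OCOC)c1C | intermediate
3 | 2-[3,5-bis(methoxymethoxy)-4-methylphenyl]-4,4,5,5-tetramethyl-1,3,2-dioxaborolane | COCOc1cc(B2OC(C)(C)C(C)(C)O2)cc(OCOC)c1C | intermediate
4 | 3,5-bis(methoxymethoxy)-4-methylphenol | COCOc1cc(O)cc(OCOC)c1C | intermediate
5 | N,2-dimethoxy-N-methylacetamide | COCC(=O)N(C)OC | starting material
6 | lithium 2-lithio-3,5-bis(methoxymethoxy)-4-methylphenoxide | COCOc1cc(O[Li])c([Li])c(OCOC)c1C | intermediate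
7 | 1-[6-hydroxy-2,4-bis(methoxymethoxy)-3-methylphenyl]-2-methoxyethan-1-one | COCC(=O)c1c(O)cc(OCOC)c(C)c1OCOC | intermediate
8 | 2,5-bis(benzyloxy)benzaldehyde | O=Cc1cc(OCc2ccccc2)ccc1OCc1ccccc1 | starting material
9 | 2,5-bis(benzyloxy)phenyl formate | O=COc1cc(OCc2ccccc2)ccc1OCc1ccccc1 | intermediate
10 | 2,5-bis(benzyloxy)phenol | Oc1cc(OCc2ccccc2)ccc1OCc1ccccc1 | intermediate
11 | 2,5-bis(benzyloxy)-4-bromophenol | Oc1cc(OCc2ccccc2)c(Br)cc1OCc1ccccc1 | intermediate
12 | 4-(benzyloxy)benzaldehyde | O=Cc1ccc(OCc2ccccc2)cc1 | starting material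
13 | 3,6-bis(benzyloxy)-4-bromo-2-{[4-(benzyloxy)phenyl](4-methylbenzenesulfonyl)methyl}phenol, racemic | Cc1ccc(cc1)S(=O)(=O)C(c1ccc(OCc2ccccc2)cc1)c1c(O)c(OCc2ccccc2)cc(Br)c1OCc1ccccc1 | intermediate
14 | 3,5-bis(benzyloxy)benzyl bromide | BrCc1cc(OCc2ccccc2)cc(OCc2ccccc2)c1 | starting material
15 | (1R,4R,5R)-4,7,7-trimethyl-6-thiabicyclo[3.2.1]octane (isothiocineole) | C[C@@H]1CC[C@@H]2C[C@H]1SC2(C)C | starting material
16 | (1R,4R,5R)-6-[3,5-bis(benzyloxy)benzyl]-4,7,7-trimethyl-6-thiabicyclo[3.2.1]octan-6-ium trifluoromethanesulfonate, single epimer at sulfur (sulfur configuration not written in the SMILES) | C[C@@H]1CC[C@@H]2C[C@H]1[S+](Cc1cc(OCc3ccccc3)cc(OCc3ccccc3)c1)C2(C)C.[O-]S(=O)(=O)C(F)(F)F | intermediate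
17 | 2,5-bis(benzyloxy)-6-[4-(benzyloxy)benzylidene]-4-bromocyclohexa-2,4-dien-1-one (o-quinone methide, alkene geometry not defined) | O=C1C(OCc2ccccc2)=CC(Br)=C(OCc2ccccc2)C1=Cc1ccc(OCc2ccccc2)cc1 | intermediate
18 | sulfonium ylide of 16, [3,5-bis(benzyloxy)phenyl]methanide on sulfur | C[C@@H]1CC[C@@H]2C[C@H]1[S+]([CH-]c1cc(OCc3ccccc3)cc(OCc3ccccc3)c1)C2(C)C | intermediate
19 | anti betaine: 3,6-bis(benzyloxy)-4-bromo-2-[(1S,2R)-2-[3,5-bis(benzyloxy)phenyl]-1-[4-(benzyloxy)phenyl]-2-(isothiocineol-6-ium-6-yl)ethyl]phenolate | C[C@@H]1CC[C@@H]2C[C@H]1[S+](C2(C)C)[C@@H](c1cc(OCc2ccccc2)cc(OCc2ccccc2)c1)[C@@H](c1ccc(OCc2ccccc2)cc1)c1c([O-])c(OCc2ccccc2)cc(Br)c1OCc1ccccc1 | intermediate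
20 | (2S,3S)-4,7-bis(benzyloxy)-2-[3,5-bis(benzyloxy)phenyl]-3-[4-(benzyloxy)phenyl]-5-bromo-2,3-dihydro-1-benzofuran | Brc1cc(OCc2ccccc2)c2c(c1OCc1ccccc1)[C@H](c1ccc(OCc3ccccc3)cc1)[C@@H](c1cc(OCc3ccccc3)cc(OCc3ccccc3)c1)O2 | intermediate
21 | (2S,3S)-4,7-bis(benzyloxy)-2-[3,5-bis(benzyloxy)phenyl]-3-[4-(benzyloxy)phenyl]-2,3-dihydro-1-benzofuran-5-yllithium | [Li]c1cc(OCc2ccccc2)c2c(c1OCc1ccccc1)[C@H](c1ccc(OCc3ccccc3)cc1)[C@@H](c1cc(OCc3ccccc3)cc(OCc3ccccc3)c1)O2 | intermediate
22 | (2S,3S)-4,7-bis(benzyloxy)-2-[3,5-bis(benzyloxy)phenyl]-3-[4-(benzyloxy)phenyl]-2,3-dihydro-1-benzofuran-5-carboxylic acid | OC(=O)c1cc(OCc2ccccc2)c2c(c1OCc1ccccc1)[C@H](c1ccc(OCc3ccccc3)cc1)[C@@H](c1cc(OCc3ccccc3)cc(OCc3ccccc3)c1)O2 | intermediate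
23 | (2S,3S)-4,7-bis(benzyloxy)-2-[3,5-bis(benzyloxy)phenyl]-3-[4-(benzyloxy)phenyl]-2,3-dihydro-1-benzofuran-5-carbonyl chloride | ClC(=O)c1cc(OCc2ccccc2)c2c(c1OCc1ccccc1)[C@H](c1ccc(OCc3ccccc3)cc1)[C@@H](c1cc(OCc3ccccc3)cc(OCc3ccccc3)c1)O2 | intermediate
24 | 1-[(2S,3S)-4,7-bis(benzyloxy)-2-[3,5-bis(benzyloxy)phenyl]-3-[4-(benzyloxy)phenyl]-2,3-dihydro-1-benzofuran-5-yl]-3-[6-hydroxy-2,4-bis(methoxymethoxy)-3-methylphenyl]-2-methoxypropane-1,3-dione (C2 of the dione unassigned; enol and hemiketal forms) | COC(C(=O)c1c(O)cc(OCOC)c(C)c1OCOC)C(=O)c1cc(OCc2ccccc2)c2c(c1OCc1ccccc1)[C@H](c1ccc(OCc3ccccc3)cc1)[C@@H](c1cc(OCc3ccccc3)cc(OCc3ccccc3)c1)O2 | intermediate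
25 | 2-[(2S,3S)-4,7-bis(benzyloxy)-2-[3,5-bis(benzyloxy)phenyl]-3-[4-(benzyloxy)phenyl]-2,3-dihydro-1-benzofuran-5-yl]-3-methoxy-5,7-bis(methoxymethoxy)-6-methyl-4H-chromen-4-one | COc1c(-c2cc(OCc4ccccc4)c3c(c2OCc2ccccc2)[C@H](c2ccc(OCc4ccccc4)cc2)[C@@H](c2cc(OCc4ccccc4)cc(OCc4ccccc4)c2)O3)oc2cc(OCOC)c(C)c(OCOC)c2c1=O | intermediate
26 | 2-[(2S,3S)-4,7-bis(benzyloxy)-2-[3,5-bis(benzyloxy)phenyl]-3-[4-(benzyloxy)phenyl]-2,3-dihydro-1-benzofuran-5-yl]-5,7-dihydroxy-3-methoxy-6-methyl-4H-chromen-4-one | COc1c(-c2cc(OCc4ccccc4)c3c(c2OCc2ccccc2)[C@H](c2ccc(OCc4ccccc4)cc2)[C@@H](c2cc(OCc4ccccc4)cc(OCc4ccccc4)c2)O3)oc2cc(O)c(C)c(O)c2c1=O | intermediate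
27 | 2-[(2S,3S)-2-(3,5-dihydroxyphenyl)-4,7-dihydroxy-3-(4-hydroxyphenyl)-2,3-dihydro-1-benzofuran-5-yl]-5,7-dihydroxy-3-methoxy-6-methyl-4H-chromen-4-one (CNP0218412.2) | COc1c(-c2cc(O)c3c(c2O)[C@H](c2ccc(O)cc2)[C@@H](c2cc(O)cc(O)c2)O3)oc2cc(O)c(C)c(O)c2c1=O | target

## Step count and risks

Total steps: 11. Longest linear sequence: 7 (steps 4, 5, 6, 8, 9, 10, 11, from 8).

Most likely to fail, with fallbacks:

Step 8 (new asymmetric annulation; ylide formation, ee and dr are untested on an o-quinone methide). The fallback keeps the C2–C3 disconnection but uses a true acyl anion and sets the stereocentres afterwards. It sets out from 13: with commercial 3,5-bis(benzyloxy)benzaldehyde, 3-benzyl-5-(2-hydroxyethyl)-4-methylthiazolium chloride and Cs2CO3 in THF, the Breslow intermediate adds to o-quinone methide 17 to give racemic 1-[3,5-bis(benzyloxy)phenyl]-2-[2,5-bis(benzyloxy)-3-bromo-6-hydroxyphenyl]-2-[4-(benzyloxy)phenyl]ethan-1-one F1. Transfer hydrogenation with dynamic kinetic resolution of the labile α-centre (RuCl(p-cymene)[(R,R)-TsDPEN], HCO2H/Et3N) gives (1R,2S)-1-[3,5-bis(benzyloxy)phenyl]-2-[2,5-bis(benzyloxy)-3-bromo-6-hydroxyphenyl]-2-[4-(benzyloxy)phenyl]ethan-1-ol F2; the syn/anti outcome would have to be checked. Mitsunobu closure (PPh3, DIAD, THF) with inversion at the carbinol carbon comes back to the route at 20.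

Step 6 (alkylation at a position flanked by OH and OBn). The fallback builds the same carbon in two carbonyl additions. It sets out from 11: magnesium-mediated ortho-formylation (MgCl2, Et3N, paraformaldehyde, MeCN, reflux) gives 3,6-bis(benzyloxy)-5-bromo-2-hydroxybenzaldehyde F3. Addition of 4-(benzyloxy)phenylmagnesium bromide (2.2 equiv, THF, 0 °C) gives 3,6-bis(benzyloxy)-4-bromo-2-{[4-(benzyloxy)phenyl](hydroxy)methyl}phenol F4. Treating F4 with p-TolSO2Na in HCO2H exchanges OH for sulfinate through the o-quinone methide and comes back to the route at 13.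

Step 3 (ring lithiation of a lithium phenoxide may be slow or compete with lateral lithiation of the methyl group). The fallback replaces C–H deprotonation by halogen–metal exchange. It sets out from 4: NBS (1.0 equiv, CH2Cl2, −78 to 0 °C) gives 2-bromo-3,5-bis(methoxymethoxy)-4-methylphenol F5. n-BuLi (2.1 equiv, THF, −78 °C) then forms the same dilithio species 6 by O–H deprotonation and Br–Li exchange, and acylation with 5 comes back to the route at 7.

## Further compounds

F1 | step 8 | 1-[3,5-bis(benzyloxy)phenyl]-2-[2,5-bis(benzyloxy)-3-bromo-6-hydroxyphenyl]-2-[4-(benzyloxy)phenyl]ethan-1-one, racemic | O=C(c1cc(OCc2ccccc2)cc(OCc2ccccc2)c1)C(c1ccc(OCc2ccccc2)cc1)c1c(O)c(OCc2ccccc2)cc(Br)c1OCc1ccccc1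
F2 | step 8 | (1R,2S)-1-[3,5-bis(benzyloxy)phenyl]-2-[2,5-bis(benzyloxy)-3-bromo-6-hydroxyphenyl]-2-[4-(benzyloxy)phenyl]ethan-1-ol | O[C@@H](c1cc(OCc2ccccc2)cc(OCc2ccccc2)c1)[C@@H](c1ccc(OCc2ccccc2)cc1)c1c(O)c(OCc2ccccc2)cc(Br)c1OCc1ccccc1
F3 | step 6 | 3,6-bis(benzyloxy)-5-bromo-2-hydroxybenzaldehyde | O=Cc1c(O)c(OCc2ccccc2)cc(Br)c1OCc1ccccc1
F4 | step 6 | 3,6-bis(benzyloxy)-4-bromo-2-{[4-(benzyloxy)phenyl](hydroxy)methyl}phenol, racemic | OC(c1ccc(OCc2ccccc2)cc1)c1c(O)c(OCc2ccccc2)cc(Br)c1OCc1ccccc1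
F5 | step 3 | 2-bromo-3,5-bis(methoxymethoxy)-4-methylphenol | COCOc1cc(O)c(Br)c(OCOC)c1C
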